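## Structural features

The target 24 is a biflavanoid built from two 2-arylchroman-3-ol units: an upper 7-hydroxy unit with a 4-hydroxyphenyl ring B (rings A, B, C) and a lower 7'-hydroxy unit with a 3,4-dihydroxyphenyl ring E (rings D, E, F). The units are joined by one bond from the sp3 carbon C4 of ring C to the aromatic carbon C6' of ring D, ortho to the 7'-hydroxyl. The upper unit has three contiguous stereocentres, C2 (R), C3 (S) and C4 (R), in an all-trans array. The lower unit has two adjacent stereocentres, C2' (S) and C3' (S), in a 2,3-cis relationship, and C4' is a methylene group. Rings A and D are resorcinol-type (no 5-oxygen), so the C4–C6' bond is robust to acid, but six phenols (one a catechol) and the two cyclic benzylic ethers O1–C2 and O1'–C2' are sensitive to oxidants, base and strong acid. The real difficulty is twofold: fixing C4 relative to C2/C3 at a carbon that carries two aryl groups, and making the contra-thermodynamic cis lower ring with its own absolute configuration. The feature used by the key step is that C4 bears two 2,4-dioxygenated aryl groups, ring A through C4a and ring D through C6'. Before the O1–C2 bond exists these are two identical resorcinol rings on a prochiral methine, so both can come from one symmetrical benzophenone, and closing ring C chooses between them and creates C4.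

## Logic of the disconnections

24 ⇒ 23. The five O–CH2Ph bonds are cut. All sensitive phenols and the C3 hydroxyl then stay masked until one neutral final operation. The forward hydrogenolysis must spare O1–C2, O1'–C2' and C4–C6'.

23 ⇒ 22 ⇒ 21. The O1'–C2' bond of ring F is cut, giving a cis-epoxide and a free C8a' phenol, which is stored as an allyl ether. This removes ring F and reduces both lower stereocentres to one epoxide. The forward step needs a neutral deallylation and a 6-endo opening at C2' with clean inversion, since only inversion on the cis-epoxide gives the cis ring.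

21 ⇒ 20 ⇒ 19. The two epoxide C–O bonds are cut, then the Z-alkene is taken back to the alkyne. The lower stereochemistry becomes a question of alkene geometry plus one catalyst-controlled oxygen transfer. The forward steps need syn semihydrogenation that leaves the allyl ethers alone and high face selectivity on a cis-β-alkylstyrene.

19 ⇒ 14 + 17. The C4a'–C4' bond is cut into an aryl nucleophile at C4a' and a primary propargylic bromide. This is the convergent point of the route: the whole ring E side chain arrives in one piece. The forward coupling must go SN2 and not SN2', and the metalation must tolerate benzyl and allyl ethers.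

17 ⇒ 16 ⇒ 15. The C–Br bond and then the aryl–alkyne bond are cut, leading back to a purchasable aryl bromide and propargyl alcohol. The demand is an efficient cross-coupling on an electron-rich aryl bromide.

14 ⇒ 13 ⇒ 12. Two O–benzyl bonds and the C4a'–I bond are cut. The only free phenol of 12 is the 7'-OH, so it can direct the halogen to its para position (C4a') and is then capped together with the C3 hydroxyl. The demand is para-selective halogenation of ring D in the presence of two other alkoxyarenes and two allyl groups.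

12 ⇒ 11. The O1–C2 bond of ring C is cut, giving a trans-epoxide whose C3 carries a methine with two identical 4-allyloxy-2-hydroxyphenyl groups. One ring, one bond and the C4 stereocentre disappear, and the precursor gains local symmetry. The forward step must be 6-endo, must invert C2 and must select one of two diastereotopic phenols.

11 ⇒ 10 ⇒ 9. Two O–Si bonds and then the epoxide C–O bonds are cut, leading to an achiral E-alkene. All absolute stereochemistry of the upper unit now rests on one catalytic epoxidation. It must deliver the (2S,3S) epoxide, which calls for the L-series ketone catalyst, and must leave the allyl ethers untouched.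

9 ⇒ 5 + 8. The C2=C3 double bond is cut into a diarylacetaldehyde and a benzylic tetrazolyl sulfone. The demand is E selectivity and carbonyl addition faster than enolisation of the aldehyde.

8 ⇒ 7 ⇒ 6. The S=O bonds and the C–S bond are cut, back to a purchasable benzylic chloride.

5 ⇒ 4 ⇒ 3 ⇒ 2 ⇒ 1. The C3–C4 bond is cut as a one-carbon homologation of a ketone (methylene transfer, then 1,2-hydride shift), followed by the O–Si and O–allyl bonds. This ends at a purchasable symmetrical benzophenone. The demands are selective alkylation of the 4-hydroxyls over the chelated 2-hydroxyls and ylide addition to a hindered, electron-rich ketone.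

## Other disconnections considered

Alternative 1: The cut is the aryl–alkyl bond C4'–C4a' of ring F. The precursor A1 is an aryl ether in which O1' already carries C2' (with ring E as its dipivalate) and a terminal C3'–C4' epoxide. BF3·OEt2 would activate the epoxide and C4a' would attack C4' in a 6-endo epoxy-arene cyclisation to give A2 with O3' set free.
- In its favour: C2' and C3' are set before the ring closes and are not touched by it, and the pivalates damp ionisation at C2'. On security of the cis relationship this is better than the chosen plan, which must pass through a labile cis-epoxide.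
- Against it here: A1 requires a hindered secondary benzylic aryl ether to be made stereospecifically at an ionisable centre. The arene can also attack through C8' (between the two ring D oxygens) or in the 5-exo sense. A second class of protecting group must be removed at the end.
- Comparison: the need to distinguish O8a' from O7' on ring D is equal in both plans. The chosen plan fixes the site of C–C bond formation unambiguously through the iodide and is shorter by the ester cleavage and the steps to the chiral epoxy ether. Mechanistically, Alternative 1 trades a stereochemical risk for a regiochemical one.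

Alternative 2: The cut removes O1–C2 and C3–C4 together. A chiral BINOL-derived phosphoric acid would dehydrate the benzhydrol A3 (ring A phenol plus a complete lower unit on the carbinol carbon) to an ortho-quinone methide, which would add to the E-alkenyl boronate A4 to give the C3-boryl flavan A5. Oxidation of the C–B bond with retention would then give the C3 hydroxyl.
- In its favour: two bonds, ring C and three stereocentres are formed in one step, and a finished lower unit is joined late. On convergence this is better than the chosen plan.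
- Against it here: the quinone methide carries a large chiral substituent at C4, so catalyst and substrate control may not match. The endo/exo preference, which decides 3,4-trans versus 3,4-cis, has no obvious bias. An alkenyl boronate is a weak 2π partner, and a stepwise cationic pathway could erode the 2,3-trans relationship.
- Comparison: both plans rely on benzylic cationic character stabilised by the ring B alkoxy group (equal). The chosen plan leaves only one stereochemical variable (C4) open at the key step, because C2 and C3 come from a stereospecific epoxide opening. Overall step counts should be similar, since A3 still needs the cis lower unit, a C6' metalation and an extra C–B oxidation.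

Alternative 3: The cut is the aryl–oxygen bond C8a'–O1'. The triflate A6, with a syn-configured 2'-hydroxy-3'-benzyloxy side chain, would undergo intramolecular C–O coupling (Pd(OAc)2, a bulky di-tert-butyl biarylphosphine, Cs2CO3) to give the hepta-O-benzyl compound A7. C2' is retained because its C–O bond is never broken.
- In its favour: the lower stereocentres would come from dihydroxylation of an E-alkene and are only carried along, so no ionisation-prone step is involved. This is better than the chosen plan on stereochemical fidelity. A7 is uniformly benzylated, so the final deprotection is equal.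
- Against it here: the two secondary hydroxyls of the syn-diol must be told apart. Palladium alkoxides of secondary alcohols can undergo β-hydride elimination instead of C–O reductive elimination, especially on an electron-rich aryl triflate such as ring D. Osmium-based dihydroxylation is not compatible with the allyl ethers of the chosen upper-unit synthesis, so its protecting groups would have to be redesigned.
- Comparison: the step count should be equal or one to two steps longer (dihydroxylation, regioselective protection, triflation, coupling). The chosen plan is shorter but carries more stereochemical risk in its last ring closure.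

Key step: step 9

Remark: inversion at C2 requires a (2S,3S)-epoxide for the 2R,3S upper unit, and this calls for the L-series Shi ketone (enantiomer of the D-fructose-derived catalyst); that ketone, 4-bromo-1,2-bis(benzyloxy)benzene and the (R,R)-salen manganese chloride complex are taken as purchasable.
Remark: the C4 descriptor changes from R (12, 13, 24) to S (14, 18–23) only because O-benzylation of the ring D phenol changes the CIP ranking; the spatial arrangement is unchanged.

Step 1
Reactants: 1 2,2',4,4'-tetrahydroxybenzophenone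
Product: 2 bis[4-(allyloxy)-2-hydroxyphenyl]methanone
Conditions: allyl bromide (2.1 equiv), K2CO3 (2.2 equiv), acetone, reflux
Reagents that add atoms: allyl bromide, C=CCBr
Why: Williamson etherification; the 4-hydroxyls are the more acidic (para to the carbonyl) and are not held in the hydrogen bond to C=O that ties up the 2-hydroxyls, so carbonate base should alkylate only the 4-positions.

Step 2
Reactants: 2 bis[4-(allyloxy)-2-hydroxyphenyl]methanone
Product: 3 bis[4-(allyloxy)-2-(tert-butyldimethylsilyloxy)phenyl]methanone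
Conditions: TBSCl, imidazole, DMAP (cat.), DMF, 40 °C
Reagents that add atoms: tert-butyldimethylsilyl chloride, CC(C)(C)[Si](C)(C)Cl
Why: Silyl ether formation on the chelated ortho-phenols; the silyl groups remove the acidic protons before the ylide step and can later be cleaved by fluoride without touching allyl, benzyl or epoxide groups.

Step 3
Reactants: 3 bis[4-(allyloxy)-2-(tert-butyldimethylsilyloxy)phenyl]methanone
Product: 5 2,2-bis[4-(allyloxy)-2-(tert-butyldimethylsilyloxy)phenyl]acetaldehyde, via diaryloxirane 4 (not isolated)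
Conditions: Me3S+ I−, n-BuLi, THF, −10 °C to rt; aqueous work-up, crude 4; then BF3·OEt2 (10 mol%), CH2Cl2, −78 °C
Reagents that add atoms: trimethylsulfonium iodide, C[S+](C)C.[I-]
Why: Corey–Chaykovsky epoxidation of the diaryl ketone followed by Meinwald rearrangement; the doubly benzylic, electron-rich oxirane opens to a tertiary cation and a 1,2-hydride shift gives the homologated diarylacetaldehyde, with no stereocentre formed.

Step 4
Reactants: 6 4-(benzyloxy)benzyl chloride
Product: 7 5-{[4-(benzyloxy)benzyl]sulfanyl}-1-phenyl-1H-tetrazole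
Conditions: 1-phenyl-1H-tetrazole-5-thiol, K2CO3, acetone, rt
Reagents that add atoms: 1-phenyl-1H-tetrazole-5-thiol, Sc1nnnn1-c1ccccc1
Why: SN2 thioetherification of the benzylic chloride by the thiolate; it prepares the Julia–Kocienski partner.

Step 5
Reactants: 7 5-{[4-(benzyloxy)benzyl]sulfanyl}-1-phenyl-1H-tetrazole
Product: 8 5-{[4-(benzyloxy)benzyl]sulfonyl}-1-phenyl-1H-tetrazole
Conditions: (NH4)6Mo7O24·4H2O (10 mol%), 30% H2O2, EtOH, 0 °C to rt
Reagents that add atoms: hydrogen peroxide, OO
Why: Molybdate-catalysed peroxide oxidation of the sulfide to the sulfone; the benzyl ether is inert.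

Step 6
Reactants: 5 2,2-bis[4-(allyloxy)-2-(tert-butyldimethylsilyloxy)phenyl]acetaldehyde; 8 5-{[4-(benzyloxy)benzyl]sulfonyl}-1-phenyl-1H-tetrazole
Product: 9 (E)-1-[4-(benzyloxy)phenyl]-3,3-bis[4-(allyloxy)-2-(tert-butyldimethylsilyloxy)phenyl]prop-1-ene
Conditions: 8, KN(SiMe3)2, THF, −78 °C, 20 min; then 5, −78 °C to rt
Reagents that add atoms: none
Why: Julia–Kocienski olefination; addition of the metalated benzylic sulfone, Smiles rearrangement and loss of SO2 and tetrazolate should give mainly the E-alkene, with the bulky diarylmethyl group reinforcing E. The anion is pre-formed and the addition run cold so that carbonyl addition outruns enolisation of the hindered α-CH; any Z isomer can be equilibrated to E with a trace of iodine.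

Step 7
Reactants: 9 (E)-1-[4-(benzyloxy)phenyl]-3,3-bis[4-(allyloxy)-2-(tert-butyldimethylsilyloxy)phenyl]prop-1-ene
Product: 10 (2S,3S)-2-[4-(benzyloxy)phenyl]-3-{bis[4-(allyloxy)-2-(tert-butyldimethylsilyloxy)phenyl]methyl}oxirane
Conditions: L-series Shi ketone (1,2:4,5-di-O-isopropylidene-β-L-erythro-2,3-hexodiulo-2,6-pyranose, 30 mol%), KHSO5, K2CO3, Bu4NHSO4 (cat.), MeCN/CH2(OMe)2/aq. Na2B4O7–Na2(EDTA) buffer (pH 10.5), 0 °C
Reagents that add atoms: potassium peroxymonosulfate, [K+].[O-]S(=O)(=O)OO
Why: Shi epoxidation; the chiral dioxirane from the L-series ketone attacks the trans-disubstituted styrene through the spiro transition state and sets C2 and C3 as S,S (the D-fructose ketone would give R,R). The electron-poor monosubstituted allyl ether alkenes react much more slowly with the electrophilic dioxirane, and 9 is achiral, so the catalyst alone decides the face.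

Step 8
Reactants: 10 (2S,3S)-2-[4-(benzyloxy)phenyl]-3-{bis[4-(allyloxy)-2-(tert-butyldimethylsilyloxy)phenyl]methyl}oxirane
Product: 11 (2S,3S)-2-[4-(benzyloxy)phenyl]-3-{bis[4-(allyloxy)-2-hydroxyphenyl]methyl}oxirane
Conditions: Bu4NF (2.2 equiv), AcOH (2.2 equiv), THF, 0 °C; neutral work-up, used at once
Reagents that add atoms: none
Why: Fluoride cleavage of the aryl silyl ethers, buffered with acetic acid so that no phenoxide is present to open the epoxide in the 5-exo sense; 11 is acid-labile and is not stored.

Step 9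
Reactants: 11 (2S,3S)-2-[4-(benzyloxy)phenyl]-3-{bis[4-(allyloxy)-2-hydroxyphenyl]methyl}oxirane
Product: 12 (2R,3S,4R)-7-(allyloxy)-4-[4-(allyloxy)-2-hydroxyphenyl]-2-[4-(benzyloxy)phenyl]chroman-3-ol
Conditions: (1S)-(+)-10-camphorsulfonic acid (10 mol%), CH2Cl2, −40 to 0 °C
Reagents that add atoms: none
Why: The sulfonic acid protonates (or hydrogen-bonds to) the epoxide oxygen, the benzylic C2–O bond is weakened by the 4-benzyloxyphenyl group, and an ortho-phenol oxygen attacks C2 from the side opposite the departing oxygen; this is the established acid-mediated opening of trans-aryl epoxides by an ortho-phenol to give 2,3-trans-flavan-3-ols. Ring C closes in the 6-endo mode at C2, because the 5-exo attack at C3 has no benzylic stabilisation under acid. C2 is set by stereospecific inversion of the (S)-epoxide carbon and becomes R, while C3 keeps the S configuration from the epoxidation, so the 2,3-trans relationship follows from the trans-epoxide. C4 is created by the choice between the two diastereotopic phenols: in the chair-like transition state the cyclising aryl group lies anti to the C3–O bond, and the other aryl group sits either anti to C2 (pseudo-equatorial, giving 3,4-trans, 4R) or gauche to both C2 and O3 (pseudo-axial, giving 3,4-cis). The pseudo-equatorial arrangement avoids the gauche and 1,3-diaxial contacts with C2 and its hydrogen and should therefore be preferred. The step needs regioselectivity, stereospecificity and group selectivity; the first two are secured by the p-alkoxyaryl group together with a weak acid in a non-nucleophilic solvent at low temperature, the third by the pseudo-equatorial preference. The ring that does not cyclise keeps a free 2-OH and a 4-O-allyl group, which differentiates the two oxygens of the future ring D.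

Step 10
Reactants: 12 (2R,3S,4R)-7-(allyloxy)-4-[4-(allyloxy)-2-hydroxyphenyl]-2-[4-(benzyloxy)phenyl]chroman-3-ol
Product: 13 (2R,3S,4R)-7-(allyloxy)-4-[4-(allyloxy)-2-hydroxy-5-iodophenyl]-2-[4-(benzyloxy)phenyl]chroman-3-ol
Conditions: N-iodosuccinimide (1.0 equiv), MeCN, −20 to 0 °C, dark
Reagents that add atoms: N-iodosuccinimide, O=C1CCC(=O)N1I
Why: Electrophilic aromatic iodination; the only free phenol activates ring D, the position para to it (the future C4a') is open and less hindered than the position between the two oxygens, and the ether rings should not react with N-iodosuccinimide without added acid. Iodine is chosen over bromine so that the later metalation can be a mild iodine–magnesium exchange.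

Step 11
Reactants: 13 (2R,3S,4R)-7-(allyloxy)-4-[4-(allyloxy)-2-hydroxy-5-iodophenyl]-2-[4-(benzyloxy)phenyl]chroman-3-ol
Product: 14 (2R,3S,4S)-7-(allyloxy)-4-[4-(allyloxy)-2-(benzyloxy)-5-iodophenyl]-3-(benzyloxy)-2-[4-(benzyloxy)phenyl]chromane
Conditions: NaH (2.5 equiv), BnBr (2.4 equiv), Bu4NI (cat.), DMF, 0 °C to rt
Reagents that add atoms: benzyl bromide, BrCc1ccccc1
Why: Williamson benzylation of the phenol and the secondary alcohol; it removes all acidic protons before the organomagnesium step and leaves O8a' as the only ring D oxygen with a different (allyl) mask.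

Step 12
Reactants: 15 4-bromo-1,2-bis(benzyloxy)benzene
Product: 16 3-[3,4-bis(benzyloxy)phenyl]prop-2-yn-1-ol
Conditions: propargyl alcohol, Pd(PPh3)2Cl2 (3 mol%), CuI (5 mol%), Et3N, 70 °C
Reagents that add atoms: prop-2-yn-1-ol, C#CCO
Why: Sonogashira coupling of the aryl bromide with the terminal alkyne.

Step 13
Reactants: 16 3-[3,4-bis(benzyloxy)phenyl]prop-2-yn-1-ol
Product: 17 4-(3-bromoprop-1-yn-1-yl)-1,2-bis(benzyloxy)benzene
Conditions: CBr4, PPh3, CH2Cl2, 0 °C
Reagents that add atoms: carbon tetrabromide, BrC(Br)(Br)Br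
Why: Appel bromination of the primary propargylic alcohol under neutral conditions.

Step 14
Reactants: 14 (2R,3S,4S)-7-(allyloxy)-4-[4-(allyloxy)-2-(benzyloxy)-5-iodophenyl]-3-(benzyloxy)-2-[4-(benzyloxy)phenyl]chromane; 17 4-(3-bromoprop-1-yn-1-yl)-1,2-bis(benzyloxy)benzene
Product: 19 (2R,3S,4S)-7-(allyloxy)-4-{4-(allyloxy)-2-(benzyloxy)-5-[3-(3,4-bis(benzyloxy)phenyl)prop-2-yn-1-yl]phenyl}-3-(benzyloxy)-2-[4-(benzyloxy)phenyl]chromane, via arylmagnesium chloride 18 (not isolated)
Conditions: iPrMgCl·LiCl (1.1 equiv), THF, −20 to 0 °C; then CuI (10 mol%), 17, −30 °C to rt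
Reagents that add atoms: none
Why: Iodine–magnesium exchange (helped by the ortho-allyloxy group, tolerant of benzyl and allyl ethers) followed by copper-catalysed SN2 coupling of the aryl Grignard reagent with a primary propargylic bromide that is substituted at the alkyne terminus; the aryl group at that terminus should disfavour SN2' attack.

Step 15
Reactants: 19 (2R,3S,4S)-7-(allyloxy)-4-{4-(allyloxy)-2-(benzyloxy)-5-[3-(3,4-bis(benzyloxy)phenyl)prop-2-yn-1-yl]phenyl}-3-(benzyloxy)-2-[4-(benzyloxy)phenyl]chromane
Product: 20 (2R,3S,4S)-7-(allyloxy)-4-{4-(allyloxy)-2-(benzyloxy)-5-[(Z)-3-(3,4-bis(benzyloxy)phenyl)prop-2-en-1-yl]phenyl}-3-(benzyloxy)-2-[4-(benzyloxy)phenyl]chromane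
Conditions: H2 (1 atm), Pd/CaCO3/Pb(OAc)2, quinoline, EtOAc, rt, stopped after one equivalent of H2
Reagents that add atoms: none
Why: Lindlar-type semihydrogenation; syn delivery of hydrogen on the poisoned palladium surface gives the Z-alkene, and the internal alkyne is reduced much faster than the allyl ether alkenes or the benzyl ethers.

Step 16
Reactants: 20 (2R,3S,4S)-7-(allyloxy)-4-{4-(allyloxy)-2-(benzyloxy)-5-[(Z)-3-(3,4-bis(benzyloxy)phenyl)prop-2-en-1-yl]phenyl}-3-(benzyloxy)-2-[4-(benzyloxy)phenyl]chromane
Product: 21 (2R,3S,4S)-7-(allyloxy)-4-{4-(allyloxy)-2-(benzyloxy)-5-{[(2S,3R)-3-(3,4-bis(benzyloxy)phenyl)oxiran-2-yl]methyl}phenyl}-3-(benzyloxy)-2-[4-(benzyloxy)phenyl]chromane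
Conditions: (R,R)-Mn(salen)Cl [salen = N,N'-bis(3,5-di-tert-butylsalicylidene)cyclohexane-1,2-diaminate] (5 mol%), 4-phenylpyridine N-oxide (20 mol%), aq. NaOCl (pH 11.3), CH2Cl2, 0 °C
Reagents that add atoms: sodium hypochlorite, [Na+].[O-]Cl
Why: Jacobsen epoxidation; the (R,R)-salen complex of trivalent manganese, oxidised by hypochlorite to the oxo species, epoxidises cis-β-alkylstyrenes in the (1R,2S) sense, which here sets C2' as R and C3' as S under catalyst control. The isolated allyl ether alkenes are poor substrates and the N-oxide additive limits cis-to-trans leakage.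

Step 17
Reactants: 21 (2R,3S,4S)-7-(allyloxy)-4-{4-(allyloxy)-2-(benzyloxy)-5-{[(2S,3R)-3-(3,4-bis(benzyloxy)phenyl)oxiran-2-yl]methyl}phenyl}-3-(benzyloxy)-2-[4-(benzyloxy)phenyl]chromane
Product: 23 (2R,3S,4S)-3-(benzyloxy)-2-[4-(benzyloxy)phenyl]-4-[(2S,3S)-7-(benzyloxy)-2-(3,4-bis(benzyloxy)phenyl)-3-hydroxychroman-6-yl]chroman-7-ol, via epoxy bisphenol 22 (not isolated)
Conditions: Pd(PPh3)4 (5 mol%), morpholine, THF, rt; pH 7 wash; then camphorsulfonic acid (10 mol%), CH2Cl2, −40 to −10 °C
Reagents that add atoms: none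
Why: Tsuji–Trost deallylation with zerovalent palladium and morpholine frees the C8a' phenol (and 7-OH) under neutral conditions; acid then triggers 6-endo opening of the cis-epoxide at benzylic C2' with inversion, which turns the (2'R,3'S) cis-epoxide into the 2,3-cis ring F with C2' S and C3' S. Only the C8a' oxygen can reach the epoxide through a six-membered transition state.

Step 18
Reactants: 23 (2R,3S,4S)-3-(benzyloxy)-2-[4-(benzyloxy)phenyl]-4-[(2S,3S)-7-(benzyloxy)-2-(3,4-bis(benzyloxy)phenyl)-3-hydroxychroman-6-yl]chroman-7-ol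
Product: 24 (2R,3S,4R)-4-[(2S,3S)-2-(3,4-dihydroxyphenyl)-3,7-dihydroxychroman-6-yl]-2-(4-hydroxyphenyl)chroman-3,7-diol
Conditions: H2 (1 atm), Pd(OH)2/C, THF/MeOH, rt
Reagents that add atoms: none
Why: Hydrogenolysis of the five benzyl ethers under neutral conditions; the cyclic benzylic ethers O1–C2 and O1'–C2' and the C4–C6' bond should not be cleaved at atmospheric pressure and room temperature.

Compound list

1 | 2,2',4,4'-tetrahydroxybenzophenone | O=C(c1ccc(O)cc1O)c1ccc(O)cc1O | starting material
2 | bis[4-(allyloxy)-2-hydroxyphenyl]methanone | O=C(c1ccc(OCC=C)cc1O)c1ccc(OCC=C)cc1O | intermediate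
3 | bis[4-(allyloxy)-2-(tert-butyldimethylsilyloxy)phenyl]methanone | O=C(c1ccc(OCC=C)cc1O[Si](C)(C)C(C)(C)C)c1ccc(OCC=C)cc1O[Si](C)(C)C(C)(C)C | intermediate
4 | 2,2-bis[4-(allyloxy)-2-(tert-butyldimethylsilyloxy)phenyl]oxirane | C1OC1(c1ccc(OCC=C)cc1O[Si](C)(C)C(C)(C)C)c1ccc(OCC=C)cc1O[Si](C)(C)C(C)(C)C | intermediate
5 | 2,2-bis[4-(allyloxy)-2-(tert-butyldimethylsilyloxy)phenyl]acetaldehyde | O=CC(c1ccc(OCC=C)cc1O[Si](C)(C)C(C)(C)C)c1ccc(OCC=C)cc1O[Si](C)(C)C(C)(C)C | intermediate
6 | 4-(benzyloxy)benzyl chloride | ClCc1ccc(OCc2ccccc2)cc1 | starting material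
7 | 5-{[4-(benzyloxy)benzyl]sulfanyl}-1-phenyl-1H-tetrazole | c1ccccc1COc1ccc(CSc2nnnn2-c2ccccc2)cc1 | intermediate
8 | 5-{[4-(benzyloxy)benzyl]sulfonyl}-1-phenyl-1H-tetrazole | c1ccccc1COc1ccc(CS(=O)(=O)c2nnnn2-c2ccccc2)cc1 | intermediate
9 | (E)-1-[4-(benzyloxy)phenyl]-3,3-bis[4-(allyloxy)-2-(tert-butyldimethylsilyloxy)phenyl]prop-1-ene | c1ccccc1COc1ccc(/C=C/C(c2ccc(OCC=C)cc2O[Si](C)(C)C(C)(C)C)c2ccc(OCC=C)cc2O[Si](C)(C)C(C)(C)C)cc1 | intermediate
10 | (2S,3S)-2-[4-(benzyloxy)phenyl]-3-{bis[4-(allyloxy)-2-(tert-butyldimethylsilyloxy)phenyl]methyl}oxirane | c1ccccc1COc1ccc([C@@H]2O[C@H]2C(c2ccc(OCC=C)cc2O[Si](C)(C)C(C)(C)C)c2ccc(OCC=C)cc2O[Si](C)(C)C(C)(C)C)cc1 | intermediate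
11 | (2S,3S)-2-[4-(benzyloxy)phenyl]-3-{bis[4-(allyloxy)-2-hydroxyphenyl]methyl}oxirane | c1ccccc1COc1ccc([C@@H]2O[C@H]2C(c2ccc(OCC=C)cc2O)c2ccc(OCC=C)cc2O)cc1 | intermediate
12 | (2R,3S,4R)-7-(allyloxy)-4-[4-(allyloxy)-2-hydroxyphenyl]-2-[4-(benzyloxy)phenyl]chroman-3-ol | c1ccccc1COc1ccc([C@H]2Oc3cc(OCC=C)ccc3[C@@H](c3ccc(OCC=C)cc3O)[C@@H]2O)cc1 | intermediate
13 | (2R,3S,4R)-7-(allyloxy)-4-[4-(allyloxy)-2-hydroxy-5-iodophenyl]-2-[4-(benzyloxy)phenyl]chroman-3-ol | c1ccccc1COc1ccc([C@H]2Oc3cc(OCC=C)ccc3[C@@H](c3cc(I)c(OCC=C)cc3O)[C@@H]2O)cc1 | intermediate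
14 | (2R,3S,4S)-7-(allyloxy)-4-[4-(allyloxy)-2-(benzyloxy)-5-iodophenyl]-3-(benzyloxy)-2-[4-(benzyloxy)phenyl]chromane | c1ccccc1COc1ccc([C@H]2Oc3cc(OCC=C)ccc3[C@@H](c3cc(I)c(OCC=C)cc3OCc3ccccc3)[C@@H]2OCc2ccccc2)cc1 | intermediate
15 | 4-bromo-1,2-bis(benzyloxy)benzene | Brc1ccc(OCc2ccccc2)c(OCc2ccccc2)c1 | starting material
16 | 3-[3,4-bis(benzyloxy)phenyl]prop-2-yn-1-ol | OCC#Cc1ccc(OCc2ccccc2)c(OCc2ccccc2)c1 | intermediate
17 | 4-(3-bromoprop-1-yn-1-yl)-1,2-bis(benzyloxy)benzene | BrCC#Cc1ccc(OCc2ccccc2)c(OCc2ccccc2)c1 | intermediate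
18 | arylmagnesium chloride derived from 14 (MgCl in place of iodine) | c1ccccc1COc1ccc([C@H]2Oc3cc(OCC=C)ccc3[C@@H](c3cc([Mg]Cl)c(OCC=C)cc3OCc3ccccc3)[C@@H]2OCc2ccccc2)cc1 | intermediate
19 | (2R,3S,4S)-7-(allyloxy)-4-{4-(allyloxy)-2-(benzyloxy)-5-[3-(3,4-bis(benzyloxy)phenyl)prop-2-yn-1-yl]phenyl}-3-(benzyloxy)-2-[4-(benzyloxy)phenyl]chromane | c1ccccc1COc1ccc([C@H]2Oc3cc(OCC=C)ccc3[C@@H](c3cc(CC#Cc4ccc(OCc5ccccc5)c(OCc5ccccc5)c4)c(OCC=C)cc3OCc3ccccc3)[C@@H]2OCc2ccccc2)cc1 | intermediate
20 | (2R,3S,4S)-7-(allyloxy)-4-{4-(allyloxy)-2-(benzyloxy)-5-[(Z)-3-(3,4-bis(benzyloxy)phenyl)prop-2-en-1-yl]phenyl}-3-(benzyloxy)-2-[4-(benzyloxy)phenyl]chromane | c1ccccc1COc1ccc([C@H]2Oc3cc(OCC=C)ccc3[C@@H](c3cc(C/C=C\c4ccc(OCc5ccccc5)c(OCc5ccccc5)c4)c(OCC=C)cc3OCc3ccccc3)[C@@H]2OCc2ccccc2)cc1 | intermediate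
21 | (2R,3S,4S)-7-(allyloxy)-4-{4-(allyloxy)-2-(benzyloxy)-5-{[(2S,3R)-3-(3,4-bis(benzyloxy)phenyl)oxiran-2-yl]methyl}phenyl}-3-(benzyloxy)-2-[4-(benzyloxy)phenyl]chromane | c1ccccc1COc1ccc([C@H]2Oc3cc(OCC=C)ccc3[C@@H](c3cc(C[C@@H]6O[C@@H]6c4ccc(OCc5ccccc5)c(OCc5ccccc5)c4)c(OCC=C)cc3OCc3ccccc3)[C@@H]2OCc2ccccc2)cc1 | intermediate
22 | (2R,3S,4S)-3-(benzyloxy)-4-{2-(benzyloxy)-5-{[(2S,3R)-3-(3,4-bis(benzyloxy)phenyl)oxiran-2-yl]methyl}-4-hydroxyphenyl}-2-[4-(benzyloxy)phenyl]chroman-7-ol | c1ccccc1COc1ccc([C@H]2Oc3cc(O)ccc3[C@@H](c3cc(C[C@@H]6O[C@@H]6c4ccc(OCc5ccccc5)c(OCc5ccccc5)c4)c(O)cc3OCc3ccccc3)[C@@H]2OCc2ccccc2)cc1 | intermediate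
23 | (2R,3S,4S)-3-(benzyloxy)-2-[4-(benzyloxy)phenyl]-4-[(2S,3S)-7-(benzyloxy)-2-(3,4-bis(benzyloxy)phenyl)-3-hydroxychroman-6-yl]chroman-7-ol | c1ccccc1COc1ccc([C@H]2Oc3cc(O)ccc3[C@@H](c3cc4c(cc3OCc3ccccc3)O[C@@H](c3ccc(OCc5ccccc5)c(OCc5ccccc5)c3)[C@@H](O)C4)[C@@H]2OCc2ccccc2)cc1 | intermediate
24 | (2R,3S,4R)-4-[(2S,3S)-2-(3,4-dihydroxyphenyl)-3,7-dihydroxychroman-6-yl]-2-(4-hydroxyphenyl)chroman-3,7-diol | Oc1ccc([C@H]2Oc3cc(O)ccc3[C@@H](c3cc4c(cc3O)O[C@@H](c3ccc(O)c(O)c3)[C@@H](O)C4)[C@@H]2O)cc1 | target

Total step count: 18. Longest linear sequence: 14 steps (steps 1, 2, 3, 6, 7, 8, 9, 10, 11, 14, 15, 16, 17, 18).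

Least certain steps

Step 9 (key step). The most likely failure is insufficient discrimination between the two diastereotopic phenols, made worse if the epoxide ionises to a free benzylic cation before the ring closes; the energy difference between the two chair-like arrangements is a conformational preference and not a hard constraint. The fallback sets out from 10 and comes back at 12. 10 is treated with one equivalent of buffered Bu4NF. Besides unchanged 10 and bisphenol 11, this gives two monophenols that are no longer related by symmetry and should be separable: the (S)-methine monosilyl monophenol F1 and its C4 epimer F2. In F1 only the phenol that leads to the 3,4-trans ring is free, so the same acid treatment gives the 7'-O-silyl flavanol F3 without any competition, and fluoride then gives 12. F2 and 11 are resilylated to 10 and recycled.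

Step 17. The likely failure is ionisation of the cis-epoxide at C2', which is strongly stabilised by the 3,4-bis(benzyloxy)phenyl group; this would cause loss of stereospecificity at C2' or a hydride shift to a ketone. The fallback sets out from 20 and comes back at 23. Z-to-E isomerisation with a catalytic amount of iodine gives the E-alkene F9. Shi epoxidation with the D-fructose-derived ketone gives the (2'R,3'R) trans-epoxide F10. Deallylation and acid closure as in step 17 give the 2,3-trans lower ring F11 (2'S,3'R); this closure tolerates cationic character because the trans ring is also the more stable one. Dess–Martin oxidation of the only free secondary alcohol (NaHCO3 buffer) gives the flavan-3-one F12, and LiBH(sec-Bu)3 reduces it from the face opposite the C2' aryl group to the cis alcohol 23.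

Step 16. The likely failure is incomplete face selection, together with cis-to-trans leakage through rotation of the benzylic radical intermediate, which an electron-rich aryl group favours; hypochlorite may also attack the alkoxyarenes. The fallback sets out from 20 and comes back at 21. It replaces the metal-oxo transfer by oxygen transfer from a chiral dioxirane (a carbohydrate-derived oxazolidinone ketone of the kind developed for cis-alkenes, with KHSO5 in buffered medium). The concerted transfer cannot scramble the alkene geometry and uses no hypochlorite; the enantiomer of the ketone that gives the (1R,2S) epoxide from cis-β-methylstyrene is chosen. It makes no new compound. If face selection is still insufficient, the detour under step 17 avoids the cis-epoxide altogether.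

Step 14. The likely failure is SN2' attack of the arylcopper species at the alkyne terminus, giving an allene instead of the propargyl arene, since both pathways are open to copper-mediated substitutions of propargylic halides. The fallback sets out from 14 and comes back at 19. The same magnesium reagent 18 is coupled (CuI cat.) with 3-bromo-1-(trimethylsilyl)prop-1-yne, whose silyl group blocks the alkyne terminus, to give the silylalkyne F7. K2CO3 in MeOH gives the terminal alkyne F8. Sonogashira coupling of F8 with 4-iodo-1,2-bis(benzyloxy)benzene (Pd(PPh3)2Cl2, CuI, Et3N, rt) gives 19, so the aryl–alkyne bond is made by cross-coupling instead of being carried in the electrophile.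

Step 6. The likely failure is enolisation of the doubly benzylic aldehyde 5 by the sulfonyl carbanion in place of addition, together with incomplete E selectivity, which is typical of benzylic sulfones. The fallback sets out from 5 and comes back at 9, with the polarity of the olefination reversed. NaBH4 reduces 5 to the 2,2-diarylethanol F4. Mitsunobu reaction with 1-phenyl-1H-tetrazole-5-thiol gives the sulfide F5, and molybdate/H2O2 oxidation gives the alkyl sulfone F6. Julia–Kocienski olefination of F6 with 4-(benzyloxy)benzaldehyde (KN(SiMe3)2, DME, −60 °C) gives 9; the aldehyde is now non-enolisable, and alkyl tetrazolyl sulfones with aryl aldehydes are reliably E-selective.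

## Further compounds

F1 | step 9 | 2-[(S)-{(2S,3S)-3-[4-(benzyloxy)phenyl]oxiran-2-yl}{4-(allyloxy)-2-(tert-butyldimethylsilyloxy)phenyl}methyl]-5-(allyloxy)phenol | c1ccccc1COc1ccc([C@@H]2O[C@H]2[C@@H](c2ccc(OCC=C)cc2O)c2ccc(OCC=C)cc2O[Si](C)(C)C(C)(C)C)cc1
F2 | step 9 | 2-[(R)-{(2S,3S)-3-[4-(benzyloxy)phenyl]oxiran-2-yl}{4-(allyloxy)-2-(tert-butyldimethylsilyloxy)phenyl}methyl]-5-(allyloxy)phenol | c1ccccc1COc1ccc([C@@H]2O[C@H]2[C@H](c2ccc(OCC=C)cc2O)c2ccc(OCC=C)cc2O[Si](C)(C)C(C)(C)C)cc1
F3 | step 9 | (2R,3S,4S)-7-(allyloxy)-4-[4-(allyloxy)-2-(tert-butyldimethylsilyloxy)phenyl]-2-[4-(benzyloxy)phenyl]chroman-3-ol | c1ccccc1COc1ccc([C@H]2Oc3cc(OCC=C)ccc3[C@@H](c3ccc(OCC=C)cc3O[Si](C)(C)C(C)(C)C)[C@@H]2O)cc1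
F4 | step 6 | 2,2-bis[4-(allyloxy)-2-(tert-butyldimethylsilyloxy)phenyl]ethanol | OCC(c1ccc(OCC=C)cc1O[Si](C)(C)C(C)(C)C)c1ccc(OCC=C)cc1O[Si](C)(C)C(C)(C)C
F5 | step 6 | 5-({2,2-bis[4-(allyloxy)-2-(tert-butyldimethylsilyloxy)phenyl]ethyl}sulfanyl)-1-phenyl-1H-tetrazole | c1ccccc1-n1nnnc1SCC(c1ccc(OCC=C)cc1O[Si](C)(C)C(C)(C)C)c1ccc(OCC=C)cc1O[Si](C)(C)C(C)(C)C
F6 | step 6 | 5-({2,2-bis[4-(allyloxy)-2-(tert-butyldimethylsilyloxy)phenyl]ethyl}sulfonyl)-1-phenyl-1H-tetrazole | c1ccccc1-n1nnnc1S(=O)(=O)CC(c1ccc(OCC=C)cc1O[Si](C)(C)C(C)(C)C)c1ccc(OCC=C)cc1O[Si](C)(C)C(C)(C)C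
F7 | step 14 | (2R,3S,4S)-7-(allyloxy)-4-{4-(allyloxy)-2-(benzyloxy)-5-[3-(trimethylsilyl)prop-2-yn-1-yl]phenyl}-3-(benzyloxy)-2-[4-(benzyloxy)phenyl]chromane | c1ccccc1COc1ccc([C@H]2Oc3cc(OCC=C)ccc3[C@@H](c3cc(CC#C[Si](C)(C)C)c(OCC=C)cc3OCc3ccccc3)[C@@H]2OCc2ccccc2)cc1
F8 | step 14 | (2R,3S,4S)-7-(allyloxy)-4-[4-(allyloxy)-2-(benzyloxy)-5-(prop-2-yn-1-yl)phenyl]-3-(benzyloxy)-2-[4-(benzyloxy)phenyl]chromane | c1ccccc1COc1ccc([C@H]2Oc3cc(OCC=C)ccc3[C@@H](c3cc(CC#C)c(OCC=C)cc3OCc3ccccc3)[C@@H]2OCc2ccccc2)cc1
F0 | step 16 | none | none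
F9 | step 17 | (2R,3S,4S)-7-(allyloxy)-4-{4-(allyloxy)-2-(benzyloxy)-5-[(E)-3-(3,4-bis(benzyloxy)phenyl)prop-2-en-1-yl]phenyl}-3-(benzyloxy)-2-[4-(benzyloxy)phenyl]chromane | c1ccccc1COc1ccc([C@H]2Oc3cc(OCC=C)ccc3[C@@H](c3cc(C/C=C/c4ccc(OCc5ccccc5)c(OCc5ccccc5)c4)c(OCC=C)cc3OCc3ccccc3)[C@@H]2OCc2ccccc2)cc1
F10 | step 17 | (2R,3S,4S)-7-(allyloxy)-4-{4-(allyloxy)-2-(benzyloxy)-5-{[(2R,3R)-3-(3,4-bis(benzyloxy)phenyl)oxiran-2-yl]methyl}phenyl}-3-(benzyloxy)-2-[4-(benzyloxy)phenyl]chromane | c1ccccc1COc1ccc([C@H]2Oc3cc(OCC=C)ccc3[C@@H](c3cc(C[C@H]6O[C@@H]6c4ccc(OCc5ccccc5)c(OCc5ccccc5)c4)c(OCC=C)cc3OCc3ccccc3)[C@@H]2OCc2ccccc2)cc1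
F11 | step 17 | (2R,3S,4S)-3-(benzyloxy)-2-[4-(benzyloxy)phenyl]-4-[(2S,3R)-7-(benzyloxy)-2-(3,4-bis(benzyloxy)phenyl)-3-hydroxychroman-6-yl]chroman-7-ol | c1ccccc1COc1ccc([C@H]2Oc3cc(O)ccc3[C@@H](c3cc4c(cc3OCc3ccccc3)O[C@@H](c3ccc(OCc5ccccc5)c(OCc5ccccc5)c3)[C@H](O)C4)[C@@H]2OCc2ccccc2)cc1
F12 | step 17 | (2S)-7-(benzyloxy)-6-{(2R,3S,4S)-3-(benzyloxy)-2-[4-(benzyloxy)phenyl]-7-hydroxychroman-4-yl}-2-[3,4-bis(benzyloxy)phenyl]chroman-3-one | c1ccccc1COc1ccc([C@H]2Oc3cc(O)ccc3[C@@H](c3cc4c(cc3OCc3ccccc3)O[C@@H](c3ccc(OCc5ccccc5)c(OCc5ccccc5)c3)C(=O)C4)[C@@H]2OCc2ccccc2)cc1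
A1 | alternative 1 | tetra-O-benzyl upper unit whose ring D oxygen O8a' is etherified with (1S)-1-[3,4-bis(pivaloyloxy)phenyl]-1-[(2S)-oxiran-2-yl]methyl (precursor of the epoxy-arene cyclisation) | c1ccccc1COc1ccc([C@H]2Oc3cc(OCc4ccccc4)ccc3[C@@H](c3ccc(cc3OCc3ccccc3)O[C@@H](c3ccc(OC(=O)C(C)(C)C)c(OC(=O)C(C)(C)C)c3)[C@@H]6CO6)[C@@H]2OCc2ccccc2)cc1
A2 | alternative 1 | protected target with free C3' hydroxyl, ring E dipivalate and four benzyl ethers | c1ccccc1COc1ccc([C@H]2Oc3cc(OCc4ccccc4)ccc3[C@@H](c3cc4c(cc3OCc3ccccc3)O[C@@H](c3ccc(OC(=O)C(C)(C)C)c(OC(=O)C(C)(C)C)c3)[C@@H](O)C4)[C@@H]2OCc2ccccc2)cc1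
A3 | alternative 2 | [4-(benzyloxy)-2-hydroxyphenyl][(2S,3S)-3,7-bis(benzyloxy)-2-(3,4-bis(benzyloxy)phenyl)chroman-6-yl]methanol (carbinol centre unassigned) | OC(c1ccc(OCc2ccccc2)cc1O)c1cc2c(cc1OCc1ccccc1)O[C@@H](c1ccc(OCc3ccccc3)c(OCc3ccccc3)c1)[C@@H](OCc1ccccc1)C2
A4 | alternative 2 | (E)-2-{2-[4-(benzyloxy)phenyl]ethenyl}-4,4,5,5-tetramethyl-1,3,2-dioxaborolane | c1ccccc1COc1ccc(/C=C/B2OC(C)(C)C(C)(C)O2)cc1
A5 | alternative 2 | per-benzyl 4-arylflavan with a pinacolboryl group at C3 | c1ccccc1COc1ccc([C@H]2Oc3cc(OCc4ccccc4)ccc3[C@@H](c3cc4c(cc3OCc3ccccc3)O[C@@H](c3ccc(OCc5ccccc5)c(OCc5ccccc5)c3)[C@@H](OCc3ccccc3)C4)[C@@H]2B2OC(C)(C)C(C)(C)O2)cc1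
A6 | alternative 3 | hepta-O-benzyl seco compound: ring D C8a' triflate carrying at C4a' the (2S,3S)-2-(benzyloxy)-3-[3,4-bis(benzyloxy)phenyl]-3-hydroxypropyl chain | c1ccccc1COc1ccc([C@H]2Oc3cc(OCc4ccccc4)ccc3[C@@H](c3cc(C[C@H](OCc4ccccc4)[C@@H](O)c4ccc(OCc5ccccc5)c(OCc5ccccc5)c4)c(OS(=O)(=O)C(F)(F)F)cc3OCc3ccccc3)[C@@H]2OCc2ccccc2)cc1
A7 | alternative 3 | hepta-O-benzyl target | c1ccccc1COc1ccc([C@H]2Oc3cc(OCc4ccccc4)ccc3[C@@H](c3cc4c(cc3OCc3ccccc3)O[C@@H](c3ccc(OCc5ccccc5)c(OCc5ccccc5)c3)[C@@H](OCc3ccccc3)C4)[C@@H]2OCc2ccccc2)cc1
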